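| flask | left-handed substrate | right-handed substrate | gas | racemization catalyst | remark | time |
|---|---|---|---|---|---|---|
| alder | 6.7 mM | 6.7 mM | 4.4 mM (held) | 0.44 mM | run made earlier |  |
| ash | 15 mM | 15 mM | 4.4 mM (held) | 0.44 mM | run made earlier |  |
| larch | 10 mM | 10 mM | 4.4 mM (held) | 0.22 mM | run made earlier |  |
| flask | 10 mM | 10 mM | 4.4 mM (held) | 0.44 mM |  | 5.0 min |

| run | time / min | left-handed product / % | right-handed product / % | left-handed substrate / % |
|---|---|---|---|---|
| alder | 0.200 | 2 | 1 | 47 |
| alder | 0.667 | 8 | 3 | 44 |
| alder | 1.00 | 17 | 8 | 43 |
| alder | 1.50 | 20 | 7 | 31 |
| alder | 2.50 | 31 | 13 | 22 |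
| alder | 3.00 | 44 | 21 | 20 |
| ash | 0.500 | 6 | 2 | 44 |
| ash | 1.00 | 9 | 5 | 43 |
| ash | 1.50 | 13 | 7 | 39 |
| ash | 2.00 | 20 | 5 | 37 |
| ash | 2.50 | 25 | 7 | 30 |
| ash | 3.00 | 29 | 10 | 28 |
| larch | 0.250 | 1 | 1 | 44 |
| larch | 0.417 | 1 | 3 | 48 |
| larch | 0.833 | 11 | 1 | 46 |
| larch | 1.50 | 16 | 6 | 37 |
| larch | 3.00 | 33 | 17 | 30 |

(scatter of a reading: 2 percentage points)

- coupling partner is single-handed; left-handed substrate and right-handed substrate are mirror images of each other, charged as a racemate, each of them at the stated concentration
- at the start none of the gas is in solution
- an excess is the difference of the two amounts in percent of their sum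
- an excess is below zero if the other one leads
- the handed part of coupling partner does not stay in what it makes, so the products of the two hands are mirror images too

- excess of left-handed product over right-handed product in the product at 15 s
- excess of left-handed product over right-handed product in the product at 5.0 min
- part of the left-handed substrate and right-handed substrate charged together that has reacted at 5.0 min

- I started from the product: I divided the rate of making left-handed product by the rate of making right-handed product, so that time dropped out, and these two rates were the pair I watched.
- I took both hands to draw on the one coupling partner, so the gas supply cancelled from that quotient, which left a constant preference, the selectivity factor, times c(left-handed substrate)/c(right-handed substrate).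
- That substrate quotient needed a reading. In alder at 3.00 min, the left-handed product taken from its own half left room for 6.00 % of left-handed substrate, yet I read more, 20 %, and right-handed substrate by difference stood at 15.0 %. So I took racemization to hold the quotient near 1, as a judgement: those two figures stood 5 percentage points apart, and each reading behind them carried a scatter of 2 points.
- The rate quotient then became a plain product ratio. Pooling the last reading of each earlier run, I read left-handed product over right-handed product as 2.21, the product ratio.
- That ratio gave me an excess of 37.7 %, to which I committed at both 15 s and 5.0 min; with time gone, it gave no conversion.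
- The forecast gave 45 % at 15 s, 36 % at 5.0 min and 77 % reacted, holding that “the excess should persist, sagging only slightly”; its early figure stood above mine.

- The flask gave 38.4 % at 15 s, 38.3 % at 5.0 min and 74.8 % reacted.

    coupling partner + left-handed substrate → left-handed product (k = 3.17 M⁻¹ s⁻¹)
    coupling partner + right-handed substrate → right-handed product (k = 1.41 M⁻¹ s⁻¹)
    left-handed substrate + racemization catalyst ⇌ right-handed substrate + racemization catalyst, rate k3*[racemization catalyst]*[left-handed substrate] forward; the back reaction follows from the equilibrium constant (k = 2400 M⁻¹ s⁻¹)
    2 racemization catalyst ⇌ resting dimer, settled at all times (K = 1000 M⁻¹)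
    gas ⇌ coupling partner, rate k5*(csat - [coupling partner]) (kL = 0.0248 s⁻¹)

- In the flask at 5.0 min, coupling used left-handed substrate at 0.013 of the forward racemization rate. The product ratio turned the reacted part of the flask into 51.5 % left-handed product, and the flask held 51.7 %. The neighbour flask with 1.8 mM of racemization catalyst reacted to 74.8 %, for which the same ratio gave 51.5 %, and at 5.0 min that neighbour flask held 51.8 % left-handed product.

The readings stem from a simulated flask for an exercise, noise included.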